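## Structural features

The target is a (2S)-flavan: a resorcinol-type ring A with a free 7-OH is fused to the dihydropyran ring C, and C2 of ring C carries ring B through C1'. Ring B has a single hydrogen (C6'); going round it, C1' bears the flavan C2, C2' a 3-methylbut-2-enyl (prenyl) group, C3' a hydroxyl, C4' the ether oxygen of ring D and C5' the carbon C4'' of ring D. Ring D is a 2'',2''-dimethyl-3'',4''-dihydropyran fused at C4'–C5'. Its two stereocentres, C3''(R) and C4''(R), are adjacent and form a cis diol, whereas C2(S) is separated from them by the whole of ring B. Four groups are fragile: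
- the trisubstituted prenyl alkene (acid, electrophilic oxidants, hydrogenation, cyclisation onto the neighbouring 3'-OH);
- the C4'' benzylic alcohol ortho to an ether oxygen (it ionises in acid, which would scramble cis and trans);
- the C2–O1 benzylic ether para to the 4'-oxygen (ring C can open through a quinone methide in hot base or strong acid, which would racemise C2);
- the electron-rich phenols.

The real difficulty is to place a cis diol of defined absolute configuration on ring D while a more electron-rich alkene is present and the remote C2 centre gives no help. A second difficulty is the contiguous substitution of ring B with three phenolic oxygens to be told apart. The key step exploits the fact that C3'' and C4'' are neighbouring carbinol carbons, C4'' bonded to C5' and C3'' bonded to the quaternary C2'' on the C4' oxygen. Each can therefore be carried as a formyl group, and a carbene can join the two with polarity reversal, closing ring D without any oxidant.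

## Logic of the disconnections

25 from 23 through 24: the last bonds cut are the two O–allyl bonds and the O–Si bond. With the 7- and 3'-phenols as allyl ethers and C3''–OH as a silyl ether, all earlier steps meet only ethers. The forward unmasking must be neutral or weakly basic, because the prenyl group, the C4'' benzylic alcohol and C2 tolerate neither acid nor hydrogenation.

23 from 22 and 21: the C4''–H bond is cut, turning the C4'' carbinol into a ketone, and the silyl group is taken off O3''. One stereocentre disappears and its control passes to its neighbour. The forward reduction needs an external hydride entering anti to the C3'' oxygen, hence a silyl ether and no hydroxyl-directed reagent.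

21 from 20: the C3''–C4'' bond is cut, which opens ring D and removes the C3'' stereocentre. Both ends then stand at the formyl level, and the precursor keeps only the C2 stereocentre. The forward step must give the two formyl groups different roles, control the face of the acceptor by the catalyst alone, and run with a base too weak to epimerise the α-ketol.

20 from 19 and 18, then 18 from 16 and 17: after oxidation-level changes the O–C2'' bond is cut. The quaternary carbon comes in as a tertiary α-bromo ester, the one tertiary electrophile that phenoxides substitute dependably, and the ester is the cheapest carrier of C3''. Ring B is left with only its own substituents. The demand is alkylation of a doubly ortho-substituted, formyl-deactivated phenoxide.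

16 from 15: the C5'–CHO bond is cut. C5' is the only open position ortho to the 4'-hydroxyl, so a phenoxide-directed formylation is regiospecific. The 4'-OH must be the only free phenol, and the conditions must not open ring C.

15 from 14, and 14 from 12 through 13: the O–S bond of the 4'-mesylate and both O–allyl bonds are cut, and the 7-oxygen returns to a silyl ether. This relay keeps the three phenolic oxygens distinct: silyl on ring A while palladium chemistry is done on ring B, mesylate on O4' while O3' is worked on, allyl for the rest. The 4'-group must not migrate to the adjacent 3'-phenoxide, which excludes acyl and silyl groups there.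

12 from 11, and 11 from 8 and 10: the C2'–CH2 bond of the prenyl group is cut as a [3,3] shift back to a 1,1-dimethylallyl ether on O3', and then the O–C bond of that ether is cut. The prenyl group thus reaches the most crowded position of ring B without an organometallic step and after C2 is in place. C2' must be the only ortho position that can rearomatise, and the tertiary ether must be made under kinetic control.

8 from 7 and 6: C4 is taken back to a ketone. The carbonyl is absent from the target but makes C2 the β-carbon of an enone. Its later removal through a benzylic cation must leave the C2–O1 bond alone; the electron-poor mesylate on ring B secures this.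

6 from 5 and 3: the C2–C1' bond is cut. This is the convergent step and sets C2. The fragments are a chromone and an arylboronic acid with no ortho substituent, which is why the prenyl group is added afterwards. The ligand must control the enantioface, under neutral conditions, since a flavanone racemises by ring opening in base.

3 from 2 and 1, 5 from 4, and 10 from 9: only heteroatom bonds are cut on commercial compounds (O–S, O–CH3 and B–O on the ring B fragment, O–Si on the ring A fragment, O–C(=O) on the tertiary allylic alcohol).

## Other disconnections considered

Alternative 1: The cut is C5'–C4'' of ring D, the aryl–carbinol bond, with C3'' already present.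
- Forward step: Me2AlCl would bind the formyl oxygen and the α-(4-methoxybenzyl)oxy oxygen of aldehyde A2 in a five-membered chelate, and C5' of ring B would attack the activated carbonyl in a six-membered Friedel–Crafts closure to the cis chromanol A1. The C3'' centre would come from Sharpless epoxidation, through epoxy alcohol A3 opened at its tertiary carbon by the phenol.
- In favour: the absolute configuration rests on a very dependable catalytic asymmetric reaction, the chelate should relay it to C4'' as cis, both carbinol carbons are formed at their final oxidation level, and ring D is finished on a small fragment before any prenyl group exists.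
- Against: C5' is activated by only one ortho oxygen and deactivated by bromine. A strong Lewis acid meets a 4-methoxybenzyl ether, a tertiary alkyl aryl ether and a product benzylic alcohol that can ionise. A1 carries a 3'-O-methyl group for which no mild removal exists once the diol and, later, the prenyl group are present. The prenyl group must still be brought to C2' after union with ring C.
- Comparison: both plans build ring D from the O4' arm. Alternative 1 forms the aryl–carbon bond with matched polarity, whereas the chosen plan joins the two carbinol carbons by umpolung and then needs a reduction. On stereochemical precedent and on redox economy within ring D, Alternative 1 is the better. On the whole route it gains nothing, because the methyl ether exchange and the late prenylation cost the steps saved, and the chosen plan keeps strong Lewis acid away from the diol.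

Alternative 2: The cut goes through ring C at C3–C4 and O1–C2, dividing the molecule into the ring A benzyl alcohol A5 and the ring B/D styrene A6.
- Forward step: a confined chiral Brønsted acid would ionise A5 to its ortho-quinone methide, which would add A6 in a hetero-Diels–Alder reaction to give A4, the catalyst pocket setting C2.
- In favour: it is the most convergent plan (two bonds, one ring and C2 in one step). No C4 oxygen has to be removed, and ring D is completed on a fragment that has no prenyl group.
- Against: a quinone methide without a substituent on its methide carbon is very reactive and poorly organised in a catalyst pocket. The catalyst must override the two stereocentres already in A6. A strong acid meets the acetonide of a benzylic diol. A4 still lacks the prenyl group, which would need a high-temperature Claisen shift of the 3'-O-allyl group to C2' and a cross-metathesis with 2-methylbut-2-ene (RuCl2(=CHPh)(PCy3)(H2IMes), the second-generation Grubbs catalyst), followed by acidic acetonide removal next to the new prenyl group.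
- Comparison: on convergence, and on avoiding the two deoxygenation steps, Alternative 2 is the better. The chosen plan has the firmer precedent for its C2-setting step (conjugate addition to a chromone) and needs no acid after the diol exists. Both plans depend on a catalyst-controlled step of limited precedent, the cycloaddition there and the aldehyde–aldehyde benzoin here.

Alternative 3: The cut is C4–C4a of ring C.
- Forward step: 9-borabicyclononane would add to the terminal vinyl group of the allylic aryl ether A8 and leave the trisubstituted prenyl alkene alone. PdCl2(dppf) with aqueous base would then couple the primary alkylborane with the ring A bromide (B-alkyl Suzuki–Miyaura) to give A7, the fully protected target.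
- In favour: this ring closure is among the most dependable C(sp3)–C(sp2) couplings, it comes late and convergently, and no C4 oxygen is involved.
- Against: C2 must first exist as a benzylic and allylic aryl ether on a para-oxygenated, ortho-substituted ring, a centre that is prone to ionisation and to [3,3] shift onto ring A and is hard to set with high fidelity. The complete ring B/D unit with prenyl group and diol must be built first on a simple arene, which lengthens the linear sequence and returns the question of how to make the diol beside a prenyl group. The acetonide again needs acid at the end.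
- Comparison: for the reliability of the ring-forming step itself, Alternative 3 is the better of the two. The chosen plan sets C2 on simple fragments by a well-precedented reaction, makes the diol without any oxidant after the prenyl group is in place, and ends with neutral deprotections.

Key step: step 16

Remarks on the chemistry.
- Compounds 20 and 21 were traced atom by atom onto 25 and need no change. The C3'' descriptor reads S in 21 and 22 and R in 23 to 25 only because the CIP rank of C4'' changes on reduction; the spatial arrangement is the same.
- The antipodes of the bisphosphine in step 4, (S)-6,6'-dimethoxy-2,2'-bis[bis(3,4,5-trifluorophenyl)phosphino]biphenyl, and of the triazolium salt in step 16 are assigned by analogy with simpler substrates. If a first run shows the opposite sense, the mirror-image ligand or salt is used and nothing else changes.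
- Prenyl means 3-methylbut-2-en-1-yl. Flavan locants are unprimed for rings A and C, primed for ring B and double-primed for ring D.

Step 1
Reactants: 1 2-methoxy-4-(4,4,5,5-tetramethyl-1,3,2-dioxaborolan-2-yl)phenol
Product: 2 2-methoxy-4-(4,4,5,5-tetramethyl-1,3,2-dioxaborolan-2-yl)phenyl methanesulfonate
Conditions: MsCl, Et3N, CH2Cl2, 0 °C
Reagents that add atoms: methanesulfonyl chloride, CS(=O)(=O)Cl
Why: O-Sulfonylation of a phenol. The mesylate is chosen for the future O4' because it survives BBr3, acid, zerovalent palladium and heat, cannot migrate to the neighbouring oxygen (substitution at sulfur needs an in-line geometry that a five-membered transition state cannot reach) and, being electron-withdrawing, later protects the C2–O1 bond from ionisation.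

Step 2
Reactants: 2 2-methoxy-4-(4,4,5,5-tetramethyl-1,3,2-dioxaborolan-2-yl)phenyl methanesulfonate
Product: 3 [3-hydroxy-4-(methanesulfonyloxy)phenyl]boronic acid
Conditions: BBr3, CH2Cl2, −78 to 0 °C; then H2O, THF
Reagents that add atoms: water, O
Why: Lewis acid cleavage of an aryl methyl ether with BBr3; the same reagent exchanges the pinacolate on boron, and hydrolysis gives the free boronic acid wanted for a base-free conjugate addition. The aryl sulfonate is inert to BBr3.

Step 3
Reactants: 4 7-hydroxychromone
Product: 5 7-(triisopropylsilyloxy)chromone
Conditions: i-Pr3SiCl, imidazole, DMF, rt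
Reagents that add atoms: chlorotriisopropylsilane, CC(C)[Si](Cl)(C(C)C)C(C)C
Why: Silylation of an acidic phenol. The bulky silyl ether is inert to the rhodium and palladium steps and to CF3CO2H, and is later exchanged for allyl in one operation.

Step 4
Reactants: 5 7-(triisopropylsilyloxy)chromone; 3 [3-hydroxy-4-(methanesulfonyloxy)phenyl]boronic acid
Product: 6 (2S)-3'-hydroxy-4'-(methanesulfonyloxy)-7-(triisopropylsilyloxy)flavanone
Conditions: [Rh(OH)(cod)]2 (2.5 mol%), (S)-MeO-F12-BIPHEP (6 mol%), CH2Cl2/H2O, 20 °C
Reagents that add atoms: none
Why: Hayashi–Miyaura rhodium-catalysed asymmetric 1,4-addition of an arylboronic acid to a chromone. The aryl–rhodium species bearing the C2-symmetric, electron-poor bisphosphine adds to one face of C2 and so sets the 2S centre. No base is used because flavanones racemise by ring opening to the chalcone.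

Step 5
Reactants: 6 (2S)-3'-hydroxy-4'-(methanesulfonyloxy)-7-(triisopropylsilyloxy)flavanone
Product: 7 (2S,4S)-3'-hydroxy-4'-(methanesulfonyloxy)-7-(triisopropylsilyloxy)flavan-4-ol
Conditions: NaBH4, THF/EtOH, 0 °C
Reagents that add atoms: none
Why: Borohydride reduction of an aryl ketone. Axial hydride delivery should give mainly the 2,4-cis alcohol (4S); this centre is erased in step 6, so its ratio does not matter.

Step 6
Reactants: 7 (2S,4S)-3'-hydroxy-4'-(methanesulfonyloxy)-7-(triisopropylsilyloxy)flavan-4-ol
Product: 8 (2S)-3'-hydroxy-4'-(methanesulfonyloxy)-7-(triisopropylsilyloxy)flavan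
Conditions: Et3SiH, CF3CO2H, CH2Cl2, 0 °C
Reagents that add atoms: none
Why: Ionic hydrogenation (Kursanov–Parnes): the C4 cation, stabilised by O1 and by the 7-oxygen, is reduced by the silane. C2 is not touched because the 4'-mesylate makes ionisation of the C2–O1 bond unfavourable. A prenyl group could not be present here, which fixes the order of events.

Step 7
Reactants: 9 2-methylbut-3-en-2-ol
Product: 10 tert-butyl 2-methylbut-3-en-2-yl carbonate
Conditions: n-BuLi, THF, −78 °C; Boc2O, to rt
Reagents that add atoms: di-tert-butyl dicarbonate, CC(C)(C)OC(=O)OC(=O)OC(C)(C)C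
Why: Acylation of a lithium tertiary alkoxide with Boc2O gives the mixed carbonate, the usual ionisable partner for palladium-catalysed tertiary allylation.

Step 8
Reactants: 8 (2S)-3'-hydroxy-4'-(methanesulfonyloxy)-7-(triisopropylsilyloxy)flavan; 10 tert-butyl 2-methylbut-3-en-2-yl carbonate
Product: 11 (2S)-4'-(methanesulfonyloxy)-3'-(2-methylbut-3-en-2-yloxy)-7-(triisopropylsilyloxy)flavan
Conditions: Pd(PPh3)4 (2 mol%), THF, 0 °C
Reagents that add atoms: none
Why: Tsuji–Trost O-allylation: the carbonate ionises irreversibly (loss of CO2) to a 1,1-dimethyl-π-allyl palladium cation, and the phenoxide attacks its more substituted terminus under kinetic control at low temperature to give the branched ether. No other allylic ether is present at this stage, so no allyl scrambling is possible.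

Step 9
Reactants: 11 (2S)-4'-(methanesulfonyloxy)-3'-(2-methylbut-3-en-2-yloxy)-7-(triisopropylsilyloxy)flavan
Product: 12 (2S)-3'-hydroxy-4'-(methanesulfonyloxy)-2'-prenyl-7-(triisopropylsilyloxy)flavan
Conditions: toluene, 120 °C (sealed tube)
Reagents that add atoms: none
Why: Aromatic Claisen rearrangement ([3,3]). Of the two ortho positions of O3' only C2' carries hydrogen, so only there can the dienone rearomatise; bonding through the terminal CH2 turns the 1,1-dimethylallyl ether into the C-prenyl group. The gem-dimethyl substitution allows a temperature far below that at which the product would cyclise or a simple allyl ether would rearrange.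

Step 10
Reactants: 12 (2S)-3'-hydroxy-4'-(methanesulfonyloxy)-2'-prenyl-7-(triisopropylsilyloxy)flavan
Product: 14 (2S)-3',7-bis(allyloxy)-4'-(methanesulfonyloxy)-2'-prenylflavan, via desilylated diphenol 13 (not isolated)
Conditions: allyl bromide, CsF, Cs2CO3, DMF, rt
Reagents that add atoms: allyl bromide, C=CCBr
Why: Fluoride-mediated desilylative alkylation of an aryl silyl ether combined with Williamson allylation of the free 3'-phenol. Fluoride frees the 7-phenoxide in the presence of allyl bromide and carbonate serves the hindered 3'-OH; the mesylate is untouched at room temperature.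

Step 11
Reactants: 14 (2S)-3',7-bis(allyloxy)-4'-(methanesulfonyloxy)-2'-prenylflavan
Product: 15 (2S)-3',7-bis(allyloxy)-4'-hydroxy-2'-prenylflavan
Conditions: LDA, THF, −78 to 0 °C; aq. NH4Cl
Reagents that add atoms: none
Why: Base-induced cleavage of an aryl mesylate: LDA removes a proton from the S-methyl group and the anion fragments to the lithium phenoxide and sulfene (E1cB). The low temperature spares the allyl ethers and C2.

Step 12
Reactants: 15 (2S)-3',7-bis(allyloxy)-4'-hydroxy-2'-prenylflavan
Product: 16 (2S)-3',7-bis(allyloxy)-5'-formyl-4'-hydroxy-2'-prenylflavan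
Conditions: MgCl2, Et3N, (CH2O)n, MeCN, 70 °C
Reagents that add atoms: paraformaldehyde (as formaldehyde), C=O
Why: Casiraghi–Skattebøl ortho-formylation: the magnesium phenoxide binds formaldehyde and delivers it to the ortho carbon, and a second formaldehyde oxidises the benzylic alkoxide by hydride transfer. C5' is the only free position ortho to O4' and no other phenol is free.

Step 13
Reactants: 16 (2S)-3',7-bis(allyloxy)-5'-formyl-4'-hydroxy-2'-prenylflavan; 17 ethyl 2-bromo-2-methylpropanoate
Product: 18 ethyl 2-{[(2S)-3',7-bis(allyloxy)-5'-formyl-2'-prenylflavan-4'-yl]oxy}-2-methylpropanoate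
Conditions: Cs2CO3, DMF, 60 °C
Reagents that add atoms: none
Why: Williamson-type substitution of a tertiary α-bromo ester by a caesium phenoxide in a dipolar aprotic solvent, the established route to 2-aryloxy-2-methylpropanoates; the adjacent ester carbonyl accelerates displacement at the tertiary carbon. An excess of the bromide makes up for its loss by elimination.

Step 14
Reactants: 18 ethyl 2-{[(2S)-3',7-bis(allyloxy)-5'-formyl-2'-prenylflavan-4'-yl]oxy}-2-methylpropanoate
Product: 19 (2S)-3',7-bis(allyloxy)-5'-(hydroxymethyl)-4'-(1-hydroxy-2-methylpropan-2-yloxy)-2'-prenylflavan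
Conditions: LiAlH4, THF, 0 °C
Reagents that add atoms: none
Why: Hydride reduction of the ester and the aldehyde to the diol, which brings both carbinol carbons to one level so that a single oxidation delivers both formyl groups.

Step 15
Reactants: 19 (2S)-3',7-bis(allyloxy)-5'-(hydroxymethyl)-4'-(1-hydroxy-2-methylpropan-2-yloxy)-2'-prenylflavan
Product: 20 (2S)-3',7-bis(allyloxy)-5'-formyl-4'-(2-methyl-1-oxopropan-2-yloxy)-2'-prenylflavan
Conditions: Dess–Martin periodinane, NaHCO3, CH2Cl2, 0 °C to rt
Reagents that add atoms: none
Why: Dess–Martin oxidation of a benzylic and a neopentyl primary alcohol under buffered, non-acidic conditions. The aliphatic aldehyde has no α-hydrogen, so it can neither enolise nor epimerise.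

Step 16
Reactants: 20 (2S)-3',7-bis(allyloxy)-5'-formyl-4'-(2-methyl-1-oxopropan-2-yloxy)-2'-prenylflavan
Product: 21 (2S,3''S)-3',7-bis(allyloxy)-2'-prenylflavan with ring D closed as the 3''-hydroxy-2'',2''-dimethyl-4''-ketone
Conditions: (5aS,10bR)-2-(pentafluorophenyl)-5a,10b-dihydro-4H,6H-indeno[2,1-b][1,2,4]triazolo[4,3-d][1,4]oxazin-2-ium tetrafluoroborate (10 mol%), i-Pr2NEt (10 mol%), toluene, 0 °C to rt, argon
Reagents that add atoms: none
Why: The triazolylidene freed by the amine adds to the C5' formyl group and proton transfer gives the conjugated enaminol (Breslow intermediate), whose nucleophilic carbon, the future C4'', adds to the formyl carbon on the ether arm, the future C3''; proton transfer and loss of the carbene give the α-ketol. The closest known reaction is the triazolium-catalysed enantioselective intramolecular crossed benzoin of 2-(2-oxoalkoxy)benzaldehydes to 3-hydroxychroman-4-ones, here with a formyl acceptor in place of a ketone. Ring D closes in the 6-exo-trig mode, the acceptor C=O lying outside the new ring. C3'' is set by the catalyst: the aminoindane wall shields one face of the enaminol and the enol O–H···O=C hydrogen bond fixes which face of the acceptor is presented, so one antipode of the salt should give 3''S whatever the distant C2 centre is. The step needs the aryl aldehyde to be the donor; this is secured because the aliphatic formyl group sits on a fully substituted carbon, where addition of the bulky N-aryl carbene is slow, while the aryl aldehyde gives a conjugated enaminol. Low temperature and a catalyst-level amount of a weak amine keep the α-ketol from epimerising or transposing through its enediol and give any enaminol formed at the wrong aldehyde little chance to expel the ring B phenoxide. No oxidant is involved, so the prenyl and allyl alkenes are untouched; air is excluded because it would oxidise the enaminol to the acid.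

Step 17
Reactants: 21 (2S,3''S)-3',7-bis(allyloxy)-2'-prenylflavan with ring D closed as the 3''-hydroxy-2'',2''-dimethyl-4''-ketone
Product: 22 (2S,3''S)-3''-O-triethylsilyl ether of 21
Conditions: Et3SiOTf, 2,6-lutidine, CH2Cl2, −78 °C
Reagents that add atoms: triethylsilyl trifluoromethanesulfonate, CC[Si](CC)(CC)OS(=O)(=O)C(F)(F)F
Why: Silylation of a hindered secondary alcohol with a silyl triflate and a hindered weak base at low temperature, under which the α-ketol does not enolise. The ether blocks hydroxyl-directed hydride delivery in step 18.

Step 18
Reactants: 22 (2S,3''S)-3''-O-triethylsilyl ether of 21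
Product: 23 (2S,3''R,4''R)-3',7-bis(allyloxy)-4''-hydroxy-2'-prenyl-3''-(triethylsilyloxy) ring D flavan (cis)
Conditions: NaBH4, THF/MeOH, −40 to −10 °C
Reagents that add atoms: none
Why: Borohydride reduction of a cyclic α-silyloxy aryl ketone under Felkin–Anh (polar) control: in the reactive half-chair the hydride enters anti to the C3''–O bond, so the new hydroxyl ends cis to the C3'' oxygen (4''R). A shift of the silyl group between the two cis oxygens would be harmless, since it is removed next.

Step 19
Reactants: 23 (2S,3''R,4''R)-3',7-bis(allyloxy)-4''-hydroxy-2'-prenyl-3''-(triethylsilyloxy) ring D flavan (cis)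
Product: 25 (3R,4R)-6-[(2S)-7-hydroxychroman-2-yl]-2,2-dimethyl-7-(3-methylbut-2-en-1-yl)chroman-3,4,8-triol (CNP0228510.2), via di-O-allyl cis-diol 24 (not isolated)
Conditions: Bu4NF, THF, 0 °C; then Pd(PPh3)4 (5 mol%), morpholine, rt
Reagents that add atoms: none
Why: Fluoride cleavage of the silyl ether, followed in the same flask by Tsuji–Trost deallylation: zerovalent palladium ionises both aryl allyl ethers and morpholine traps the π-allyl cation. Both stages are neutral to weakly basic, so the prenyl alkene, the benzylic cis diol and C2 are not endangered.

Compound list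

1 | 2-methoxy-4-(4,4,5,5-tetramethyl-1,3,2-dioxaborolan-2-yl)phenol | COc1cc(B2OC(C)(C)C(C)(C)O2)ccc1O | starting material
2 | 2-methoxy-4-(4,4,5,5-tetramethyl-1,3,2-dioxaborolan-2-yl)phenyl methanesulfonate | COc1cc(B2OC(C)(C)C(C)(C)O2)ccc1OS(C)(=O)=O | intermediate
3 | [3-hydroxy-4-(methanesulfonyloxy)phenyl]boronic acid | OB(O)c1ccc(OS(C)(=O)=O)c(O)c1 | intermediate
4 | 7-hydroxychromone | O=c1ccoc2cc(O)ccc12 | starting material
5 | 7-(triisopropylsilyloxy)chromone | O=c1ccoc2cc(O[Si](C(C)C)(C(C)C)C(C)C)ccc12 | intermediate
6 | (2S)-3'-hydroxy-4'-(methanesulfonyloxy)-7-(triisopropylsilyloxy)flavanone | CS(=O)(=O)Oc1ccc(cc1O)[C@@H]1CC(=O)c2ccc(O[Si](C(C)C)(C(C)C)C(C)C)cc2O1 | intermediate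
7 | (2S,4S)-3'-hydroxy-4'-(methanesulfonyloxy)-7-(triisopropylsilyloxy)flavan-4-ol | CS(=O)(=O)Oc1ccc(cc1O)[C@@H]1C[C@H](O)c2ccc(O[Si](C(C)C)(C(C)C)C(C)C)cc2O1 | intermediate
8 | (2S)-3'-hydroxy-4'-(methanesulfonyloxy)-7-(triisopropylsilyloxy)flavan | CS(=O)(=O)Oc1ccc(cc1O)[C@@H]1CCc2ccc(O[Si](C(C)C)(C(C)C)C(C)C)cc2O1 | intermediate
9 | 2-methylbut-3-en-2-ol | C=CC(C)(C)O | starting material
10 | tert-butyl 2-methylbut-3-en-2-yl carbonate | C=CC(C)(C)OC(=O)OC(C)(C)C | intermediate
11 | (2S)-4'-(methanesulfonyloxy)-3'-(2-methylbut-3-en-2-yloxy)-7-(triisopropylsilyloxy)flavan | CS(=O)(=O)Oc1ccc(cc1OC(C)(C)C=C)[C@@H]1CCc2ccc(O[Si](C(C)C)(C(C)C)C(C)C)cc2O1 | intermediate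
12 | (2S)-3'-hydroxy-4'-(methanesulfonyloxy)-2'-prenyl-7-(triisopropylsilyloxy)flavan | CC(C)=CCc1c([C@@H]2CCc3ccc(O[Si](C(C)C)(C(C)C)C(C)C)cc3O2)ccc(OS(C)(=O)=O)c1O | intermediate
13 | (2S)-3',7-dihydroxy-4'-(methanesulfonyloxy)-2'-prenylflavan (desilylated diphenol, not isolated) | CC(C)=CCc1c([C@@H]2CCc3ccc(O)cc3O2)ccc(OS(C)(=O)=O)c1O | intermediate
14 | (2S)-3',7-bis(allyloxy)-4'-(methanesulfonyloxy)-2'-prenylflavan | CC(C)=CCc1c([C@@H]2CCc3ccc(OCC=C)cc3O2)ccc(OS(C)(=O)=O)c1OCC=C | intermediate
15 | (2S)-3',7-bis(allyloxy)-4'-hydroxy-2'-prenylflavan | CC(C)=CCc1c([C@@H]2CCc3ccc(OCC=C)cc3O2)ccc(O)c1OCC=C | intermediate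
16 | (2S)-3',7-bis(allyloxy)-5'-formyl-4'-hydroxy-2'-prenylflavan | CC(C)=CCc1c([C@@H]2CCc3ccc(OCC=C)cc3O2)cc(C=O)c(O)c1OCC=C | intermediate
17 | ethyl 2-bromo-2-methylpropanoate | CCOC(=O)C(C)(C)Br | starting material
18 | ethyl 2-{[(2S)-3',7-bis(allyloxy)-5'-formyl-2'-prenylflavan-4'-yl]oxy}-2-methylpropanoate | CC(C)=CCc1c([C@@H]2CCc3ccc(OCC=C)cc3O2)cc(C=O)c(OC(C)(C)C(=O)OCC)c1OCC=C | intermediate
19 | (2S)-3',7-bis(allyloxy)-5'-(hydroxymethyl)-4'-(1-hydroxy-2-methylpropan-2-yloxy)-2'-prenylflavan | CC(C)=CCc1c([C@@H]2CCc3ccc(OCC=C)cc3O2)cc(CO)c(OC(C)(C)CO)c1OCC=C | intermediate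
20 | (2S)-3',7-bis(allyloxy)-5'-formyl-4'-(2-methyl-1-oxopropan-2-yloxy)-2'-prenylflavan (dialdehyde) | CC(C)=CCc1c([C@@H]2CCc3ccc(OCC=C)cc3O2)cc(C=O)c(OC(C)(C)C=O)c1OCC=C | intermediate
21 | (2S,3''S)-3',7-bis(allyloxy)-2'-prenylflavan with ring D as 3''-hydroxy-2'',2''-dimethyl-4''-ketone (ketol) | CC(C)=CCc1c([C@@H]2CCc3ccc(OCC=C)cc3O2)cc2c(c1OCC=C)OC(C)(C)[C@H](O)C2=O | intermediate
22 | (2S,3''S)-3''-O-triethylsilyl ether of 21 | CC(C)=CCc1c([C@@H]2CCc3ccc(OCC=C)cc3O2)cc2c(c1OCC=C)OC(C)(C)[C@H](O[Si](CC)(CC)CC)C2=O | intermediate
23 | (2S,3''R,4''R)-3',7-bis(allyloxy)-4''-hydroxy-2'-prenyl-3''-(triethylsilyloxy) ring D flavan (cis) | CC(C)=CCc1c([C@@H]2CCc3ccc(OCC=C)cc3O2)cc2c(c1OCC=C)OC(C)(C)[C@H](O[Si](CC)(CC)CC)[C@@H]2O | intermediate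
24 | (2S,3''R,4''R)-3',7-bis(allyloxy)-3'',4''-dihydroxy-2'-prenyl ring D flavan (di-O-allyl cis-diol, not isolated) | CC(C)=CCc1c([C@@H]2CCc3ccc(OCC=C)cc3O2)cc2c(c1OCC=C)OC(C)(C)[C@H](O)[C@@H]2O | intermediate
25 | (3R,4R)-6-[(2S)-7-hydroxychroman-2-yl]-2,2-dimethyl-7-(3-methylbut-2-en-1-yl)chroman-3,4,8-triol | CC(C)=CCc1c([C@@H]2CCc3ccc(O)cc3O2)cc2c(c1O)OC(C)(C)[C@H](O)[C@@H]2O | target

Total step count: 19 (steps 1 to 3 and 7 prepare fragments and a reagent). Longest linear sequence: 17 steps (1, 2, 4 to 6, 8 to 19).

Least certain steps

Step 16 (key step). Three things may go wrong.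
- The carbene may engage the wrong formyl group. The α-aryloxy aldehyde, once converted into its enaminol, can expel the ring B phenoxide and end as an ester, or it can act as donor and give the transposed ketol.
- Facial discrimination at the acceptor aldehyde may be insufficient, because closures between two aldehydes are less documented than aldehyde–ketone closures.
- The product may epimerise or transpose through its enediol under the base.

Fallback: the route leaves at 15 and returns at 21, using an alkene that only ring D possesses.
- Copper-catalysed O-alkylation of 15 with 3-chloro-3-methylbut-1-yne (CuCl2, DBU, MeCN, 0 °C) would give the aryl 1,1-dimethylpropargyl ether F1.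
- Heating (N,N-diethylaniline, 140 °C) would convert it by propargyl Claisen shift and electrocyclisation at C5' into the 2'',2''-dimethylchromene F2.
- Jacobsen–Katsuki epoxidation with the (R,R)-(salen)MnCl complex of trivalent manganese (N,N'-bis(3,5-di-tert-butylsalicylidene)cyclohexane-1,2-diamine ligand; NaOCl, 4-phenylpyridine N-oxide, CH2Cl2, 0 °C) should give the (3''R,4''R)-epoxide F3. This oxidant strongly prefers the conjugated cis alkene of ring D over the isolated prenyl and allyl alkenes.
- Dilute aqueous HClO4 in THF at 0 °C would open it at C4'' to the 3'',4''-diol F4. Its C4'' configuration does not matter, because MnO2 in CH2Cl2 then oxidises only the benzylic alcohol and gives 21.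

Step 13. The substitution at the tertiary bromide by a doubly ortho-substituted, formyl-deactivated phenoxide may be slower than elimination of the bromide to the methacrylate, and prolonged heating with base prolongs the exposure of C2. Fallback: the route leaves at 16 and returns at 19. Compound 16 is treated with 2-bromo-2-methylpropanoic acid and powdered NaOH in 2-methyltetrahydrofuran at 40 °C. The carboxylate closes to an α-lactone, a much less hindered and more reactive electrophile than the bromo ester, which the phenoxide opens at the tertiary carbon to give the aryloxy acid F5. LiAlH4 in THF reduces the acid and the aldehyde of F5 to 19.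

Step 12. Prolonged heating of the 4'-phenoxide with amine may erode the C2 configuration through reversible, phenoxide-driven opening of ring C (quinone methide), and the hydroxymethyl intermediate may be diverted to ethers. Fallback: the route leaves at 15 and returns at 16 without any phenoxide. Nagata ortho-hydroxymethylation (PhB(OH)2, paraformaldehyde, catalytic propanoic acid, toluene, reflux with water removal) would give the 2-phenyl-4H-1,3,2-benzodioxaborin F6. Transesterification with propane-1,3-diol frees the salicyl alcohol F7, and MnO2 in CH2Cl2 oxidises it to 16.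

Step 4. The electron-rich 7-silyloxychromone may insert slowly, so that protodeboronation of 3 outruns addition, and any reversible opening of the flavanone would lower the enantiomeric purity. Fallback: the route leaves at 5 and 3 and returns at 7. A racemic conjugate addition with Pd(OCOCF3)2 and 2,2'-bipyridine (divalent palladium, aqueous solvent, 60 °C) would give the racemic flavanone F8. Asymmetric transfer hydrogenation with RuCl(p-cymene)(TsDPEN) and HCO2H/Et3N, using the antipode that reduces the 2S enantiomer faster, would then act as a kinetic resolution. It gives 7 and leaves the unreduced (2R)-flavanone F9, which is removed by chromatography.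

Step 18. Facial selectivity may be poor, because the face anti to the silyloxy group is also the face shadowed by the pseudoaxial C2'' methyl group in one of the two half-chairs. Fallback: the route leaves at 21 and returns at 24, and control passes from the substrate to a catalyst. Asymmetric transfer hydrogenation of the free ketol 21 with RuCl(p-cymene)(TsDPEN) and HCO2H/Et3N, using the antipode that delivers hydride to give 4''R, should give 24 directly. Step 19 then needs only its palladium stage.

Further compounds

F1 | step 16 | (2S)-3',7-bis(allyloxy)-4'-(2-methylbut-3-yn-2-yloxy)-2'-prenylflavan | CC(C)=CCc1c([C@@H]2CCc3ccc(OCC=C)cc3O2)ccc(OC(C)(C)C#C)c1OCC=C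
F2 | step 16 | (2S)-3',7-bis(allyloxy)-2'-prenylflavan with ring D as 2'',2''-dimethyl-2H-pyran (chromene) | CC(C)=CCc1c([C@@H]2CCc3ccc(OCC=C)cc3O2)cc2c(c1OCC=C)OC(C)(C)C=C2
F3 | step 16 | (2S,3''R,4''R)-3'',4''-epoxide of F2 | CC(C)=CCc1c([C@@H]2CCc3ccc(OCC=C)cc3O2)cc2c(c1OCC=C)OC(C)(C)[C@@H]1O[C@H]21
F4 | step 16 | (2S,3''R,4''S)-3',7-bis(allyloxy)-3'',4''-dihydroxy-2'-prenyl ring D flavan (trans diol) | CC(C)=CCc1c([C@@H]2CCc3ccc(OCC=C)cc3O2)cc2c(c1OCC=C)OC(C)(C)[C@H](O)[C@H]2O
F5 | step 13 | 2-{[(2S)-3',7-bis(allyloxy)-5'-formyl-2'-prenylflavan-4'-yl]oxy}-2-methylpropanoic acid | CC(C)=CCc1c([C@@H]2CCc3ccc(OCC=C)cc3O2)cc(C=O)c(OC(C)(C)C(=O)O)c1OCC=C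
F6 | step 12 | (2S)-3',7-bis(allyloxy)-2'-prenylflavan with O4' and C5' bridged as a 2-phenyl-4H-1,3,2-benzodioxaborin | CC(C)=CCc1c([C@@H]2CCc3ccc(OCC=C)cc3O2)cc2c(c1OCC=C)OB(c1ccccc1)OC2
F7 | step 12 | (2S)-3',7-bis(allyloxy)-4'-hydroxy-5'-(hydroxymethyl)-2'-prenylflavan | CC(C)=CCc1c([C@@H]2CCc3ccc(OCC=C)cc3O2)cc(CO)c(O)c1OCC=C
F8 | step 4 | racemic 3'-hydroxy-4'-(methanesulfonyloxy)-7-(triisopropylsilyloxy)flavanone | CS(=O)(=O)Oc1ccc(cc1O)C1CC(=O)c2ccc(O[Si](C(C)C)(C(C)C)C(C)C)cc2O1
F9 | step 4 | (2R)-3'-hydroxy-4'-(methanesulfonyloxy)-7-(triisopropylsilyloxy)flavanone | CS(=O)(=O)Oc1ccc(cc1O)[C@H]1CC(=O)c2ccc(O[Si](C(C)C)(C(C)C)C(C)C)cc2O1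
F0 | step 18 | none | none
A1 | alternative 1 | (3R,4R)-6-bromo-8-methoxy-3-(4-methoxybenzyloxy)-2,2-dimethylchroman-4-ol | c1c(Br)cc2c(c1OC)OC(C)(C)[C@H](OCc3ccc(OC)cc3)[C@@H]2O
A2 | alternative 1 | (2S)-3-(4-bromo-2-methoxyphenoxy)-2-(4-methoxybenzyloxy)-3-methylbutanal | COc1cc(Br)ccc1OC(C)(C)[C@H](OCc1ccc(OC)cc1)C=O
A3 | alternative 1 | (2R)-(3,3-dimethyloxiran-2-yl)methanol | OC[C@H]1OC1(C)C
A4 | alternative 2 | (2S)-3'-O-allyl-7-O-triisopropylsilyl flavan without prenyl group, ring D (3''R,4''R)-diol as acetonide | c1c([C@@H]2CCc3ccc(O[Si](C(C)C)(C(C)C)C(C)C)cc3O2)cc2c(c1OCC=C)OC(C)(C)[C@H](OC(C)(C)O4)[C@@H]24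
A5 | alternative 2 | 2-(hydroxymethyl)-5-(triisopropylsilyloxy)phenol | OCc1ccc(O[Si](C(C)C)(C(C)C)C(C)C)cc1O
A6 | alternative 2 | (3R,4R)-8-(allyloxy)-2,2-dimethyl-6-vinylchroman-3,4-diol acetonide | c1c(C=C)cc2c(c1OCC=C)OC(C)(C)[C@H](OC(C)(C)O4)[C@@H]24
A7 | alternative 3 | protected target: 7- and 3'-O-tert-butyldimethylsilyl, ring D (3''R,4''R)-diol as acetonide, (2S) | CC(C)=CCc1c([C@@H]2CCc3ccc(O[Si](C)(C)C(C)(C)C)cc3O2)cc2c(c1O[Si](C)(C)C(C)(C)C)OC(C)(C)[C@H](OC(C)(C)O4)[C@@H]24
A8 | alternative 3 | (S)-1-aryl-prop-2-enyl 2-bromo-5-(tert-butyldimethylsilyloxy)phenyl ether carrying the protected ring B/D unit of A7 | CC(C)=CCc1c([C@H](C=C)Oc2cc(O[Si](C)(C)C(C)(C)C)ccc2Br)cc2c(c1O[Si](C)(C)C(C)(C)C)OC(C)(C)[C@H](OC(C)(C)O4)[C@@H]24
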